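Count the reagent before weighing the preference of the catalyst.

all flasks: free catalyst 160 mM; impurity 34 mM

| run | left-handed substrate | right-handed substrate | reagent | remark | time |
|---|---|---|---|---|---|
| Thursday's | 1 M | 1 M | 0.80 M | the very flask that is asked about, followed so far |  |
| Monday's | 0.67 M | 0.67 M | 0.80 M | run made earlier |  |
| flask | 1.0 M | 1.0 M | 0.800 M |  | 6.0 d |

| run | time / d | right-handed substrate / % | left-handed substrate / % | left-handed product / % |
|---|---|---|---|---|
| Thursday's | 0.125 | 40.9 | 28.0 | 21.9 |
| Thursday's | 0.333 | 39.5 | 25.4 | 25.4 |
| Thursday's | 0.625 | 39.7 | 23.0 | 26.8 |
| Thursday's | 1.04 | 38.8 | 23.8 | 26.3 |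
| Thursday's | 1.67 | 38.2 | 22.6 | 26.6 |
| Thursday's | 2.08 | 38.3 | 24.1 | 26.2 |
| Thursday's | 2.50 | 37.8 | 22.9 | 26.6 |
| Monday's | 0.208 | 37.8 | 21.7 | 28.3 |
| Monday's | 0.625 | 35.5 | 18.1 | 32.9 |
| Monday's | 1.25 | 34.3 | 15.4 | 33.6 |
| Monday's | 1.67 | 34.8 | 15.9 | 34.3 |
| Monday's | 2.50 | 34.5 | 15.4 | 33.5 |
| Monday's | 3.00 | 34.1 | 14.9 | 35.2 |
| Monday's | 4.00 | 33.1 | 15.5 | 34.1 |

(each reading ± 0.5 percentage points)

* whether the excess of right-handed substrate over left-handed substrate among what is left of the two reaches 80% by 6.0 d (no / yes)
* the highest excess of right-handed substrate over left-handed substrate among what is left of the two up to 6.0 d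

- free catalyst is single-handed; left-handed substrate and right-handed substrate are mirror images of each other, charged as a racemate, each of them at the stated concentration

The flask is a kinetic resolution, and the bench rule assumes that each reagent consumed takes one substrate with it. Thursday's last reading has lost 0.786 M of substrate against 0.800 M of reagent, which fits that assumption. The rule gives the reagent ceiling: the excess left if all the reagent went to the left-handed substrate, which is the reagent charge divided by both substrate charges minus the reagent charge, here 66.7%. That is below the 80% asked, so this reckoning answers no. The formula stops working where the reagent equals the left-handed charge, since the ceiling reaches 100% there; this flask stands at a ratio of 0.800.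

A ceiling is a bound, not a promise: Monday's run has lost 0.689 M by its last reading, less than its 0.80 M of reagent. The reagent is also shared between the two substrates, so where the substrate lost equals the reagent charge, the excess is the ceiling times the preference, the left-handed loss minus the right-handed loss over their sum. Thursday's readings put the preference at 41.5% first and 37.9% last. The last value gives 25.3% as the excess at a loss equal to the reagent charge, and this reckoning commits to that figure for the top.

The forecast says no and 25.5%, a little above this reckoning, and says of the late creep of right-handed substrate: “That drift lowers the excess, so the excess peaks early”.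

The flask gives no and 25.7%, under the ceiling of 66.7%, with reagent down to 2.91% of its charge at 6.00 d.

    reagent + free catalyst + left-handed substrate → free catalyst + left-handed product (k = 7.80 /M²/h)
    reagent + free catalyst + right-handed substrate → free catalyst + right-handed product (k = 2.60 /M²/h)
    free catalyst + impurity → spent catalyst A (k = 150 /M/h)
    free catalyst → spent catalyst B (k = 0.0170 /h)
    2 free catalyst → spent catalyst C (k = 3.60 /M/h)

The forecast's top belongs to this reagent charge, and a change of that charge moves it. With 0.48 M of reagent and the rest held, the ceiling falls to 31.6%. That neighbouring flask has lost 0.474 M of substrate at its end, less than Thursday's run at its first reading, so the reckoning takes the first preference of 41.5%, and the product is 13.1%. That neighbouring flask ends with 32.9% left-handed and 43.5% right-handed substrate, and its top is 13.9%.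

The numbers in the tables were computed from invented constants, and the scatter is random.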